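**Plan**

- Retrosynthesis: the C13(=C16H2)–C14(OH) unit is cut back to a (13R,14R)-epoxy alcohol and then to the (E)-13-en-15-ol; C13=C14 is cut to a C13 methyl ketone; the C4 methyl group and the C3 hydrogens are cut back to a cyclic β-keto ester; the C4–C5 and C9–C10 ring bonds and the C8=C17 alkene are then cut in one operation to an acyclic β-keto ester, itself cut at C1–C2 to an acetoacetate dianion and an allylic bromide from (E)-geranylacetone.
- Forward: the chain is joined at C1–C2; ring A (C4–C5) and ring B (C9–C10) arise in one oxidative radical cascade that ends in the 8(17)-methylene; C4 is then methylated, C3 deoxygenated and the side chain completed.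
- Enabling feature: C4 carries the ester carbon C19, so with a temporary C3 ketone it is the radical-forming α-carbon of a β-keto ester. C5/C10 and C9/C8 are the termini of two (E)-trisubstituted alkenes of a head-to-tail isoprenoid chain, C8 bears the methyl group (C17) that becomes the exocyclic methylene, and C13/C16 are the acetyl group of geranylacetone.
- Stereochemistry: C5, C9 and C10 from chair–chair folding under control of a (+)-8-phenylmenthyl ester; C4 by α-face methylation relayed from the C10 methyl group; C14 by catalytic Sharpless epoxidation with D-(−)-diethyl tartrate.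

Key step: step 6

Assumption: isomerically pure (E)-geranylacetone and (+)-8-phenylmenthol are bought; the (+)-auxiliary is assumed, by analogy with related Mn(III) cyclisations of its β-keto esters, to lead to the 5α-H/10β-methyl series (its antipode would be used otherwise).

**Route**

Step 1
Reactants: 1 (E)-geranylacetone
Product: 2 2-[(3E)-4,8-dimethylnona-3,7-dien-1-yl]-2-methyl-1,3-dioxolane
Conditions: HOCH2CH2OH, PPTS (cat.), benzene, reflux, Dean–Stark
Reagents that add atoms: ethylene glycol, OCCO
Why: Acid-catalysed ketalisation with azeotropic removal of water masks the methyl ketone against the dianion of step 5, and PPTS is too weak an acid to protonate the trisubstituted alkenes.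

Step 2
Reactants: 2 2-[(3E)-4,8-dimethylnona-3,7-dien-1-yl]-2-methyl-1,3-dioxolane
Product: 3 (2E,6E)-2,6-dimethyl-9-(2-methyl-1,3-dioxolan-2-yl)nona-2,6-dien-1-ol
Conditions: SeO2 (0.3 equiv), t-BuOOH (in decane, 2.5 equiv), CH2Cl2, 0 °C → rt
Reagents that add atoms: selenium dioxide, O=[Se]=O; tert-butyl hydroperoxide, CC(C)(C)OO
Why: Catalytic SeO2 allylic oxidation (ene reaction, then [2,3]-sigmatropic shift) attacks the terminal, most electron-rich trisubstituted alkene at its (E)-methyl group, which gives the (E)-allylic alcohol and so fixes the C10=C5 geometry needed later for the trans ring fusion.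

Step 3
Reactants: 3 (2E,6E)-2,6-dimethyl-9-(2-methyl-1,3-dioxolan-2-yl)nona-2,6-dien-1-ol
Product: 4 2-[(3E,7E)-9-bromo-4,8-dimethylnona-3,7-dien-1-yl]-2-methyl-1,3-dioxolane
Conditions: CBr4, PPh3, CH2Cl2, 0 °C
Reagents that add atoms: carbon tetrabromide, BrC(Br)(Br)Br
Why: Appel bromination converts the primary allylic alcohol into the bromide under neutral conditions, without allylic transposition and without loss of the ketal.

Step 4
Reactants: 5 (+)-8-phenylmenthol, (1S,2R,5S)-5-methyl-2-(2-phenylpropan-2-yl)cyclohexan-1-ol; 6 2,2,6-trimethyl-4H-1,3-dioxin-4-one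
Product: 8 (+)-8-phenylmenthyl acetoacetate, via acetylketene 7 (not isolated)
Conditions: xylene, 140 °C, acetone distilled off
Reagents that add atoms: none
Why: Thermal retro-[4+2] fragmentation of the dioxinone releases acetylketene, which acylates even the hindered secondary auxiliary alcohol (acetoacetylation).

Step 5
Reactants: 8 (+)-8-phenylmenthyl acetoacetate; 4 2-[(3E,7E)-9-bromo-4,8-dimethylnona-3,7-dien-1-yl]-2-methyl-1,3-dioxolane
Product: 10 (+)-8-phenylmenthyl (6E,10E)-6,10-dimethyl-3,14-dioxopentadeca-6,10-dienoate 14-ethylene ketal, via acetoacetate dianion 9 (not isolated)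
Conditions: NaH, THF, 0 °C; n-BuLi, 0 °C; then 4, 0 °C → rt; H2O
Reagents that add atoms: none
Why: Acetoacetate dianion alkylation: the more basic terminal (γ) carbanion displaces the allylic bromide by SN2, which joins C1–C2 and leaves both (E)-alkenes untouched.

Step 6
Reactants: 10 (+)-8-phenylmenthyl (6E,10E)-6,10-dimethyl-3,14-dioxopentadeca-6,10-dienoate 14-ethylene ketal
Product: 12 (+)-8-phenylmenthyl 3,13-dioxo-14,15,19-trinorlabd-8(17)-en-18-oate, via bicyclic ketal 11 (not isolated)
Conditions: Mn(OAc)3·2H2O (2.2 equiv), Cu(OAc)2·H2O (1 equiv), Yb(OTf)3 (1 equiv), CF3CH2OH, −5 °C → rt; then 1 M HCl, THF, rt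
Reagents that add atoms: water, O
Why: Mn(III) oxidises the chelated β-keto ester enolate of 10 to the electrophilic C4 radical, which adds to C5 of the (E)-C5=C10 alkene; the tertiary C10 radical then adds to C9 of the (E)-C8=C9 alkene, and the tertiary C8 radical is captured by Cu(II) and loses a C17 hydrogen by β-hydride elimination to give the exocyclic C8=C17 alkene. The closest known reaction type is the Mn(OAc)3/Cu(OAc)2 oxidative free-radical polyene cyclisation of unsaturated β-keto esters, including its lanthanide-triflate-assisted variant with 8-phenylmenthyl esters. Ring A closes by C4–C5 bond formation (6-endo-trig) and ring B by C9–C10 bond formation (6-endo-trig), both through chair transition states. The trans ring fusion (5α-H, 10β-methyl) and the equatorial 9β side chain follow from chair–chair folding of the E,E-diene; C4 forms with the ester equatorial but stays epimerisable and is only fixed in step 8; the absolute sense comes from the auxiliary, whose phenyl ring should shield one face of the Yb/Mn-chelated planar dicarbonyl radical so that C5 bonds to the open face. The step needs face selectivity at C4, 6-endo over 5-exo closure and exocyclic over endocyclic alkene formation: the first is secured by the auxiliary, the second by the trisubstituted alkenes (attack at the less substituted terminus gives tertiary radicals), the third by the preference of the organocopper intermediate to lose the most accessible (methyl) β-hydrogen; the C13 carbonyl, whether still ketalised or already freed, has no 1,3-dicarbonyl partner and does not enter the cascade, and the acidic work-up completes its release.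

Step 7
Reactants: 12 (+)-8-phenylmenthyl 3,13-dioxo-14,15,19-trinorlabd-8(17)-en-18-oate
Product: 14 methyl 3,13-dioxo-14,15,19-trinorlabd-8(17)-en-18-oate, via α-oxoketene 13 (not isolated)
Conditions: MeOH (excess), DMAP (0.3 equiv), toluene, 110 °C, sealed tube
Reagents that add atoms: methanol, CO
Why: Thermal transesterification of an enolisable β-keto ester: the enol of 12 expels the bulky auxiliary alcohol to give the α-oxoketene, which the large excess of methanol captures; this exchange needs the hydrogen at C4, which is why the C4 methyl group is introduced only afterwards.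

Step 8
Reactants: 14 methyl 3,13-dioxo-14,15,19-trinorlabd-8(17)-en-18-oate
Product: 15 methyl 3,13-dioxo-14,15-dinorlabd-8(17)-en-19-oate
Conditions: MeI, K2CO3, acetone, 50 °C
Reagents that add atoms: iodomethane, CI
Why: C-Alkylation of the cyclic β-keto ester enolate: iodomethane should approach C4 from the α-face, anti to the axial C10 methyl group that blocks the β-face by a 1,3-diaxial interaction, so the new methyl becomes equatorial (4α) and the ester axial (4β, C19), as in the classical alkylations of 3-oxo-4-carboalkoxy-10-methyl-trans-decalins.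

Step 9
Reactants: 15 methyl 3,13-dioxo-14,15-dinorlabd-8(17)-en-19-oate
Product: 16 15-ethyl 19-methyl (13E)-3-oxolabda-8(17),13-diene-15,19-dioate
Conditions: (EtO)2P(O)CH2CO2Et, NaH, THF, 0 °C → 50 °C
Reagents that add atoms: triethyl phosphonoacetate, CCOC(=O)CP(=O)(OCC)OCC
Why: Horner–Wadsworth–Emmons olefination should take place only at the unhindered C13 methyl ketone (the C3 ketone is flanked by the quaternary C4) and give mainly the (E)-enoate, the Z-isomer being removed by chromatography.

Step 10
Reactants: 16 15-ethyl 19-methyl (13E)-3-oxolabda-8(17),13-diene-15,19-dioate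
Product: 17 15-ethyl 19-methyl (13E)-3β-hydroxylabda-8(17),13-diene-15,19-dioate
Conditions: NaBH4, MeOH/THF, 0 °C
Reagents that add atoms: none
Why: Borohydride reduces the C3 ketone (axial hydride delivery should give the equatorial 3β-alcohol, whose configuration is immaterial because the centre is removed) and leaves the conjugated ester and the hindered C19 ester untouched.

Step 11
Reactants: 17 15-ethyl 19-methyl (13E)-3β-hydroxylabda-8(17),13-diene-15,19-dioate
Product: 18 15-ethyl 19-methyl (13E)-3β-[(imidazol-1-yl)carbothioyloxy]labda-8(17),13-diene-15,19-dioate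
Conditions: 1,1′-thiocarbonyldiimidazole (2 equiv), DMAP (cat.), ClCH2CH2Cl, 80 °C
Reagents that add atoms: 1,1′-thiocarbonyldiimidazole, S=C(n1ccnc1)n1ccnc1
Why: Neutral thioacylation (first stage of the Barton–McCombie deoxygenation) avoids the strong base that could trigger retro-aldol cleavage of the β-hydroxy ester.

Step 12
Reactants: 18 15-ethyl 19-methyl (13E)-3β-[(imidazol-1-yl)carbothioyloxy]labda-8(17),13-diene-15,19-dioate
Product: 19 15-ethyl 19-methyl (13E)-labda-8(17),13-diene-15,19-dioate
Conditions: Bu3SnH (1.5 equiv), AIBN (cat.), toluene, 110 °C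
Reagents that add atoms: none
Why: Barton–McCombie radical deoxygenation: the stannyl radical adds to the thiocarbonyl group, the C3–O bond fragments, and the secondary C3 radical, which has no alkene within cyclisation range, is reduced by the tin hydride.

Step 13
Reactants: 19 15-ethyl 19-methyl (13E)-labda-8(17),13-diene-15,19-dioate
Product: 20 methyl (13E)-15-hydroxylabda-8(17),13-dien-19-oate
Conditions: DIBAL-H (2.3 equiv), CH2Cl2, −78 °C; Rochelle salt
Reagents that add atoms: none
Why: DIBAL-H reduces the unhindered conjugated ethyl ester to the allylic alcohol by 1,2-reduction at low temperature, whereas the axial, neopentyl-type C19 methyl ester should be too hindered to react.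

Step 14
Reactants: 20 methyl (13E)-15-hydroxylabda-8(17),13-dien-19-oate
Product: 21 methyl (13R,14R)-13,14-epoxy-15-hydroxylabd-8(17)-en-19-oate
Conditions: Ti(OiPr)4 (10 mol %), D-(−)-diethyl tartrate (12 mol %), t-BuOOH (in decane, 2 equiv), 4 Å MS, CH2Cl2, −20 °C
Reagents that add atoms: tert-butyl hydroperoxide, CC(C)(C)OO
Why: Katsuki–Sharpless asymmetric epoxidation: with D-(−)-diethyl tartrate the titanium-bound peroxide is delivered to the face of the (E)-allylic alcohol that gives the (13R,14R)-epoxide, under reagent control independent of the remote decalin, and the isolated C8=C17 alkene is not epoxidised.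

Step 15
Reactants: 21 methyl (13R,14R)-13,14-epoxy-15-hydroxylabd-8(17)-en-19-oate
Product: 22 methyl (14S)-14,15-dihydroxylabda-8(17),13(16)-dien-19-oate (CNP0185041.1)
Conditions: Ti(OiPr)4 (2 equiv), CH2Cl2, rt; aq. tartaric acid
Reagents that add atoms: none
Why: Titanium-alkoxide-mediated isomerisation of a 2,3-epoxy alcohol to a 3-ene-1,2-diol: titanium bound to O15 activates the tertiary C13–O bond while an alkoxide ligand removes a proton from the C16 methyl group, which is cis to C15, in a syn elimination; the C14–O bond is not touched, so the configuration set in step 14 becomes 14S in the diol.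

**Compound list**

1 | (E)-geranylacetone, (5E)-6,10-dimethylundeca-5,9-dien-2-one | CC(=O)CC/C=C(\C)CCC=C(C)C | starting material
2 | 2-[(3E)-4,8-dimethylnona-3,7-dien-1-yl]-2-methyl-1,3-dioxolane | CC1(CC/C=C(\C)CCC=C(C)C)OCCO1 | intermediate
3 | (2E,6E)-2,6-dimethyl-9-(2-methyl-1,3-dioxolan-2-yl)nona-2,6-dien-1-ol | CC1(CC/C=C(\C)CC/C=C(\C)CO)OCCO1 | intermediate
4 | 2-[(3E,7E)-9-bromo-4,8-dimethylnona-3,7-dien-1-yl]-2-methyl-1,3-dioxolane | CC1(CC/C=C(\C)CC/C=C(\C)CBr)OCCO1 | intermediate
5 | (+)-8-phenylmenthol, (1S,2R,5S)-5-methyl-2-(2-phenylpropan-2-yl)cyclohexan-1-ol | O[C@H]1C[C@@H](C)CC[C@@H]1C(C)(C)c1ccccc1 | starting material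
6 | 2,2,6-trimethyl-4H-1,3-dioxin-4-one | CC1=CC(=O)OC(C)(C)O1 | starting material
7 | acetylketene | CC(=O)C=C=O | intermediate (not isolated)
8 | (+)-8-phenylmenthyl acetoacetate | CC(=O)CC(=O)O[C@H]1C[C@@H](C)CC[C@@H]1C(C)(C)c1ccccc1 | intermediate
9 | sodium lithium dianion of 8 | [CH2-]C(=O)[CH-]C(=O)O[C@H]1C[C@@H](C)CC[C@@H]1C(C)(C)c1ccccc1.[Na+].[Li+] | intermediate (not isolated)
10 | (+)-8-phenylmenthyl (6E,10E)-6,10-dimethyl-3,14-dioxopentadeca-6,10-dienoate 14-ethylene ketal | CC1(CC/C=C(\C)CC/C=C(\C)CCC(=O)CC(=O)O[C@H]2C[C@@H](C)CC[C@@H]2C(C)(C)c2ccccc2)OCCO1 | intermediate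
11 | (+)-8-phenylmenthyl 13,13-(ethylenedioxy)-3-oxo-14,15,19-trinorlabd-8(17)-en-18-oate (4α-ester, 4β-H, 5α-H, 9β-chain, 10β-Me) | CC1(CC[C@H]2C(=C)CC[C@@H]3[C@]2(C)CCC(=O)[C@H]3C(=O)O[C@H]4C[C@@H](C)CC[C@@H]4C(C)(C)c4ccccc4)OCCO1 | intermediate (not isolated)
12 | (+)-8-phenylmenthyl 3,13-dioxo-14,15,19-trinorlabd-8(17)-en-18-oate (4α-ester, 4β-H) | CC(=O)CC[C@H]1C(=C)CC[C@@H]2[C@]1(C)CCC(=O)[C@H]2C(=O)O[C@H]3C[C@@H](C)CC[C@@H]3C(C)(C)c3ccccc3 | intermediate
13 | 4-(oxomethylidene)-14,15,18,19-tetranorlabd-8(17)-ene-3,13-dione (α-oxoketene) | CC(=O)CC[C@H]1C(=C)CC[C@@H]2[C@]1(C)CCC(=O)C2=C=O | intermediate (not isolated)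
14 | methyl 3,13-dioxo-14,15,19-trinorlabd-8(17)-en-18-oate (4α-ester, 4β-H) | CC(=O)CC[C@H]1C(=C)CC[C@@H]2[C@]1(C)CCC(=O)[C@H]2C(=O)OC | intermediate
15 | methyl 3,13-dioxo-14,15-dinorlabd-8(17)-en-19-oate (4α-Me, 4β-CO2Me) | CC(=O)CC[C@H]1C(=C)CC[C@@H]2[C@]1(C)CCC(=O)[C@]2(C)C(=O)OC | intermediate
16 | 15-ethyl 19-methyl (13E)-3-oxolabda-8(17),13-diene-15,19-dioate | CCOC(=O)/C=C(\C)CC[C@H]1C(=C)CC[C@@H]2[C@]1(C)CCC(=O)[C@]2(C)C(=O)OC | intermediate
17 | 15-ethyl 19-methyl (13E)-3β-hydroxylabda-8(17),13-diene-15,19-dioate | CCOC(=O)/C=C(\C)CC[C@H]1C(=C)CC[C@@H]2[C@]1(C)CC[C@H](O)[C@]2(C)C(=O)OC | intermediate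
18 | 15-ethyl 19-methyl (13E)-3β-[(imidazol-1-yl)carbothioyloxy]labda-8(17),13-diene-15,19-dioate | CCOC(=O)/C=C(\C)CC[C@H]1C(=C)CC[C@@H]2[C@]1(C)CC[C@H](OC(=S)n3ccnc3)[C@]2(C)C(=O)OC | intermediate
19 | 15-ethyl 19-methyl (13E)-labda-8(17),13-diene-15,19-dioate | CCOC(=O)/C=C(\C)CC[C@H]1C(=C)CC[C@@H]2[C@]1(C)CCC[C@]2(C)C(=O)OC | intermediate
20 | methyl (13E)-15-hydroxylabda-8(17),13-dien-19-oate (methyl isocupressate) | OC/C=C(\C)CC[C@H]1C(=C)CC[C@@H]2[C@]1(C)CCC[C@]2(C)C(=O)OC | intermediate
21 | methyl (13R,14R)-13,14-epoxy-15-hydroxylabd-8(17)-en-19-oate | OC[C@H]1O[C@]1(C)CC[C@H]2C(=C)CC[C@@H]3[C@]2(C)CCC[C@]3(C)C(=O)OC | intermediate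
22 | methyl (4S,5R,9S,10R,14S)-14,15-dihydroxylabda-8(17),13(16)-dien-19-oate | C=C(CC[C@H]1C(=C)CC[C@@H]2[C@]1(C)CCC[C@]2(C)C(=O)OC)[C@H](O)CO | target

**Step count and risks**

Total steps: 15. Longest linear sequence: 14 (steps 1–3 and 5–15, from 1); step 4 is a one-step side branch.

Steps most likely to fail:

1. Step 6. What may go wrong: insufficient face discrimination by the ester auxiliary in a two-ring cascade, interruption after the first ring, or over-oxidation of the still enolisable product. The fallback uses catalyst control instead of auxiliary control and group transfer instead of oxidative termination. It sets out from 4, which is alkylated with the dianion of methyl acetoacetate (NaH, n-BuLi, THF, 0 °C) to methyl (6E,10E)-6,10-dimethyl-3,14-dioxopentadeca-6,10-dienoate 14-ethylene ketal F1. Selenenylation at the α-carbon (PhSeCl, pyridine, CH2Cl2, 0 °C) gives methyl (6E,10E)-6,10-dimethyl-3,14-dioxo-2-(phenylselanyl)pentadeca-6,10-dienoate 14-ethylene ketal F2. A chiral magnesium bis(oxazoline) Lewis acid (Mg(ClO4)2, ligand, 4 Å MS, toluene, −78 °C, UV light) should effect an enantioselective phenylselanyl-group-transfer tandem radical cyclisation to methyl 13,13-(ethylenedioxy)-3-oxo-8α-(phenylselanyl)-14,15,19-trinorlabdan-18-oate F3. Oxidation (H2O2, pyridine, CH2Cl2, 0 °C), syn elimination of the selenoxide towards the C17 methyl group and work-up with 1 M HCl/THF come back to the route at 14, so the auxiliary exchange of step 7 is bypassed as well.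

2. Step 15. What may go wrong: proton loss from C12 instead of C16, or capture of the developing C13 cation by the C8=C17 alkene (pimarane-type ring closure) or by isopropoxide. The fallback makes the ene-diol from an ester dienolate instead of an epoxide. It sets out from 19: LDA/HMPA, THF, −78 °C removes a proton from C16 (the γ-methyl group syn to the ester), and the dienolate is hydroxylated at C14 with an enantiopure (camphorsulfonyl)oxaziridine (the antipode that gives 14S) to 15-ethyl 19-methyl (14S)-14-hydroxylabda-8(17),13(16)-diene-15,19-dioate F4. LiBH4, THF, 0 °C should reduce only the unhindered α-hydroxy ethyl ester and comes back to the route at 22.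

3. Step 11. What may go wrong: incomplete thioacylation of the hindered 3β-hydroxyl next to the quaternary C4, or retro-aldol cleavage of the β-hydroxy ester on prolonged heating. The fallback replaces the radical deoxygenation by an ionic hydrazone reduction. It sets out from 16: TsNHNH2, AcOH (cat.), EtOH, reflux gives 15-ethyl 19-methyl (13E)-3-(tosylhydrazono)labda-8(17),13-diene-15,19-dioate F5. Catecholborane, CHCl3, 0 °C, then NaOAc·3H2O, reflux, should bring about loss of sulfinate and dinitrogen and comes back to the route at 19, bypassing steps 10–12.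

**Further compounds**

F1 | step 6 | methyl (6E,10E)-6,10-dimethyl-3,14-dioxopentadeca-6,10-dienoate 14-ethylene ketal | CC1(CC/C=C(\C)CC/C=C(\C)CCC(=O)CC(=O)OC)OCCO1
F2 | step 6 | methyl (6E,10E)-6,10-dimethyl-3,14-dioxo-2-(phenylselanyl)pentadeca-6,10-dienoate 14-ethylene ketal | CC1(CC/C=C(\C)CC/C=C(\C)CCC(=O)C([Se]c2ccccc2)C(=O)OC)OCCO1
F3 | step 6 | methyl 13,13-(ethylenedioxy)-3-oxo-8α-(phenylselanyl)-14,15,19-trinorlabdan-18-oate | CC1(CC[C@H]2[C@](C)([Se]c4ccccc4)CC[C@@H]3[C@]2(C)CCC(=O)[C@H]3C(=O)OC)OCCO1
F4 | step 15 | 15-ethyl 19-methyl (14S)-14-hydroxylabda-8(17),13(16)-diene-15,19-dioate | CCOC(=O)[C@@H](O)C(=C)CC[C@H]1C(=C)CC[C@@H]2[C@]1(C)CCC[C@]2(C)C(=O)OC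
F5 | step 11 | 15-ethyl 19-methyl (13E)-3-(tosylhydrazono)labda-8(17),13-diene-15,19-dioate | CCOC(=O)/C=C(\C)CC[C@H]1C(=C)CC[C@@H]2[C@]1(C)CCC(=NNS(=O)(=O)c3ccc(C)cc3)[C@]2(C)C(=O)OC
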